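## Retrosynthetic overview

1. Target 25 comes from the ten-membered (Z,Z,Z)-triene acid 24. A Pd(II) 1,4-acetoxylactonisation of the C3=C4–C5=C6 diene sets C6–O, C3–OAc and the Z C4=C5 bond, and the γ-lactone is the last ring formed.
2. Acid 24 comes from trienone 19 by reagent-controlled reduction and acetylation at C9 and oxidation of C12 to the acid.
3. Trienone 19 comes from the eight-membered lactone 17 (ring O, C9, C10, C1, C2, C3, C4, C5). Carbonyl methylenation supplies C8, and a [3,3] shift replaces the ring oxygen by C8, C7 and C6, so the ring grows from 8 to 10 atoms.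
4. Enabling feature: at the diene oxidation level, C9(=O)–C8–C7–C6=C5 of the carbocycle is a γ,δ-unsaturated ketone. The remaining ring atoms C9–C10=C1–C2–C3=C4–C5 form a symmetric (Z,Z)-skipped diene whose two ends one oxygen can bridge to an eight-membered ring.
5. Lactone 17 comes from hydroxy acid 15, which comes from enal 6 (double Z-selective Wittig of 1 with 2) and alkyne 10 (from the Roche ester 7). Ring order: 8-ring lactone, then 10-ring carbocycle, then γ-lactone.

Key step: step 11

Remark: germacranolide numbering is used throughout. C6 is the lactone carbinol carbon, C7 the ring-fusion carbon bearing C11, C3 and C9 the acetoxy carbons, C4 and C10 the methyl-bearing olefin carbons, and C12 the lactone carbonyl. Both antipodes of MIB and of the CBS catalyst are taken as purchasable catalysts.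

## Route

Step 1
Reactants: 1 propane-1,3-diylbis(triphenylphosphonium) dibromide; 2 1-[(tert-butyldimethylsilyl)oxy]propan-2-one (2 equiv)
Product: 4 (2Z,5Z)-1,7-bis[(tert-butyldimethylsilyl)oxy]-2,6-dimethylhepta-2,5-diene, via bis-ylide 3 (not isolated)
Conditions: KHMDS (2.1 equiv), THF, −78 → 0 °C; then 2, −78 °C → rt
Reagents that add atoms: none
Why: Double Wittig olefination; non-stabilised ylides add to α-silyloxy methyl ketones under kinetic control so that the CH2OSi group ends cis to the ylide chain, which should set both trisubstituted Z-alkenes (C3=C4 and C1=C10) in one operation.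

Step 2
Reactants: 4 (2Z,5Z)-1,7-bis[(tert-butyldimethylsilyl)oxy]-2,6-dimethylhepta-2,5-diene
Product: 5 (2Z,5Z)-2,6-dimethylhepta-2,5-diene-1,7-diol
Conditions: camphorsulfonic acid (10 mol %), MeOH, 0 °C → rt
Reagents that add atoms: none
Why: Acid-catalysed methanolysis of primary allylic silyl ethers (protecting-group removal) should leave the skipped Z,Z-diene untouched; no stereocentre is involved.

Step 3
Reactants: 5 (2Z,5Z)-2,6-dimethylhepta-2,5-diene-1,7-diol
Product: 6 (2Z,5Z)-7-hydroxy-2,6-dimethylhepta-2,5-dienal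
Conditions: activated MnO2, CH2Cl2, rt, stopped at partial conversion; recovered 5 is recycled
Reagents that add atoms: none
Why: Allylic alcohol oxidation with MnO2 differentiates the two equivalent ends statistically, is neutral enough to keep the Z-enal geometry, and stopping early avoids the strongly C2–H-acidic dialdehyde.

Step 4
Reactants: 7 methyl (S)-3-hydroxy-2-methylpropanoate
Product: 8 methyl (S)-3-[(tert-butyldimethylsilyl)oxy]-2-methylpropanoate
Conditions: TBSCl, imidazole, CH2Cl2, 0 °C → rt
Reagents that add atoms: tert-butyldimethylsilyl chloride, CC(C)(C)[Si](C)(C)Cl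
Why: Standard silylation of a primary alcohol; the purchased stereocentre (later C11) is not touched.

Step 5
Reactants: 8 methyl (S)-3-[(tert-butyldimethylsilyl)oxy]-2-methylpropanoate
Product: 9 (S)-3-[(tert-butyldimethylsilyl)oxy]-2-methylpropanal
Conditions: DIBAL-H (1.05 equiv), CH2Cl2, −78 °C; aq. Rochelle salt
Reagents that add atoms: none
Why: Partial ester reduction with DIBAL-H at low temperature stops at the aldehyde level, and the α-stereocentre is retained if the aldehyde is used at once.

Step 6
Reactants: 9 (S)-3-[(tert-butyldimethylsilyl)oxy]-2-methylpropanal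
Product: 10 (R)-tert-butyldimethyl[(2-methylbut-3-yn-1-yl)oxy]silane
Conditions: dimethyl (1-diazo-2-oxopropyl)phosphonate, K2CO3, MeOH, 0 °C → rt
Reagents that add atoms: dimethyl (1-diazo-2-oxopropyl)phosphonate, COP(=O)(OC)C(=[N+]=[N-])C(C)=O
Why: Seyferth–Gilbert homologation in the Ohira–Bestmann variant adds the terminal alkyne carbon (later C6) under mild base; the geometry at C11 is unchanged and only the descriptor switches from S to R.

Step 7
Reactants: 10 (R)-tert-butyldimethyl[(2-methylbut-3-yn-1-yl)oxy]silane; 6 (2Z,5Z)-7-hydroxy-2,6-dimethylhepta-2,5-dienal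
Product: 13 (2Z,5Z,7R,8E,10R)-11-[(tert-butyldimethylsilyl)oxy]-2,6,10-trimethylundeca-2,5,8-triene-1,7-diol, via alkenylzirconocene 11 (not isolated), via alkenylzinc 12 (not isolated)
Conditions: 10, Cp2Zr(H)Cl, CH2Cl2, rt; change to toluene; Me2Zn, −65 °C; (+)-MIB (10 mol %); 6 (pre-treated with 1 equiv Me2Zn), −30 → 0 °C; aq. NH4Cl
Reagents that add atoms: none
Why: Syn hydrozirconation fixes the E C6=C7 alkene, and after Zr-to-Zn transmetalation the amino-alcohol-catalysed enantioselective alkenylzinc addition directs the alkenyl group to the Re face of the enal, so the C5 carbinol (7R in 13) is set by the catalyst.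

Step 8
Reactants: 13 (2Z,5Z,7R,8E,10R)-11-[(tert-butyldimethylsilyl)oxy]-2,6,10-trimethylundeca-2,5,8-triene-1,7-diol
Product: 14 (2Z,5Z,7R,8E,10R)-11-[(tert-butyldimethylsilyl)oxy]-7-hydroxy-2,6,10-trimethylundeca-2,5,8-trienal
Conditions: TEMPO (10 mol %), PhI(OAc)2 (1.1 equiv), CH2Cl2, 0 °C → rt
Reagents that add atoms: none
Why: The oxoammonium (TEMPO/PhI(OAc)2) oxidation prefers the unhindered primary allylic alcohol over the secondary bis-allylic one and is known to preserve Z-enal geometry.

Step 9
Reactants: 14 (2Z,5Z,7R,8E,10R)-11-[(tert-butyldimethylsilyl)oxy]-7-hydroxy-2,6,10-trimethylundeca-2,5,8-trienal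
Product: 15 (2Z,5Z,7R,8E,10R)-11-[(tert-butyldimethylsilyl)oxy]-7-hydroxy-2,6,10-trimethylundeca-2,5,8-trienoic acid
Conditions: NaClO2, NaH2PO4, 2-methylbut-2-ene, t-BuOH/H2O, 0 °C → rt
Reagents that add atoms: sodium chlorite, [Na+].[O-]Cl=O
Why: Pinnick oxidation converts the enal to the acid without touching the free secondary alcohol, while the scavenger removes HOCl from the olefins.

Step 10
Reactants: 15 (2Z,5Z,7R,8E,10R)-11-[(tert-butyldimethylsilyl)oxy]-7-hydroxy-2,6,10-trimethylundeca-2,5,8-trienoic acid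
Product: 17 (3Z,6Z,8R)-8-{(1E,3R)-4-[(tert-butyldimethylsilyl)oxy]-3-methylbut-1-en-1-yl}-3,7-dimethyl-5,8-dihydro-2H-oxocin-2-one, via mixed anhydride 16 (not isolated)
Conditions: 2-methyl-6-nitrobenzoic anhydride (1.3 equiv), DMAP (3 equiv), CH2Cl2, high dilution, slow addition of 15, rt
Reagents that add atoms: none
Why: Shiina lactonisation; the two Z-alkenes hold C9 and the C5 hydroxyl on the same side of C2, which should favour eight-membered ring closure, and C5 keeps its configuration because only the O–H bond reacts.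

Step 11
Reactants: 17 (3Z,6Z,8R)-8-{(1E,3R)-4-[(tert-butyldimethylsilyl)oxy]-3-methylbut-1-en-1-yl}-3,7-dimethyl-5,8-dihydro-2H-oxocin-2-one
Product: 19 (2Z,5Z,7Z,9R)-9-{(2R)-1-[(tert-butyldimethylsilyl)oxy]propan-2-yl}-2,6-dimethylcyclodeca-2,5,7-trien-1-one, via dienol ether 18 (not isolated)
Conditions: Cp2TiMe2 (2.5 equiv), toluene, BHT, dark, 75 °C; then 105 °C
Reagents that add atoms: dimethyltitanocene, C[Ti](C)(C1C=CC=C1)C1C=CC=C1
Why: Petasis methylenation turns the lactone carbonyl into the exocyclic enol ether 18, an allyl vinyl ether that undergoes a Claisen [3,3] shift in the same pot: C8–C7 forms, O–C5 breaks, and the ring oxygen is replaced in the ring by C8, C7 and C6 (8 → 10) while it becomes the C9 ketone oxygen. The closest known reaction type is the methylenation/Claisen ring expansion of lactones that carry a vinyl group on the carbinol carbon, which gives cycloalkenones two atoms larger. The ten-membered ring is closed through a six-centre transition state bridged by the five-atom chain C10=C1–C2–C3=C4 (bicyclo[5.3.1]-like), and no other ring is closed. C7 is the only new stereocentre and is fixed by suprafacial 1,3-chirality transfer from C5; because C8 is an unsubstituted CH2 terminus, chair and boat give the same result, so the outcome depends only on the E geometry of C6=C7 and on the geometry of the new C5=C6 bond. That bond should be Z because the ring torsion C9–O–C5–C4 of the eight-membered ring is gauche, which places C4 pseudo-axial on the transition-state ring. The step needs selectivity for the exocyclic allyl arm (C5–C6=C7) over the endocyclic arm (C5–C4=C3, which would contract the ring to a cyclohexenone); that path must pass a bicyclo[3.3.1]non-1-ene-like bridgehead-olefin geometry on a C4-methylated allyl unit and should therefore need a much higher temperature.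

Step 12
Reactants: 19 (2Z,5Z,7Z,9R)-9-{(2R)-1-[(tert-butyldimethylsilyl)oxy]propan-2-yl}-2,6-dimethylcyclodeca-2,5,7-trien-1-one
Product: 20 (1R,2Z,5Z,7Z,9R)-9-{(2R)-1-[(tert-butyldimethylsilyl)oxy]propan-2-yl}-2,6-dimethylcyclodeca-2,5,7-trien-1-ol
Conditions: (S)-Me-CBS (20 mol %), catecholborane (1.8 equiv), toluene, −78 °C
Reagents that add atoms: none
Why: CBS reduction; the α-methyl alkenyl flank (C10) acts as the large group and C8H2 as the small one, so the (S)-catalyst should deliver the 9R carbinol by reagent control, and catecholborane at low temperature spares the olefins.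

Step 13
Reactants: 20 (1R,2Z,5Z,7Z,9R)-9-{(2R)-1-[(tert-butyldimethylsilyl)oxy]propan-2-yl}-2,6-dimethylcyclodeca-2,5,7-trien-1-ol
Product: 21 (1R,2Z,5Z,7Z,9R)-9-{(2R)-1-[(tert-butyldimethylsilyl)oxy]propan-2-yl}-2,6-dimethylcyclodeca-2,5,7-trien-1-yl acetate
Conditions: Ac2O, pyridine, DMAP (cat.), CH2Cl2, 0 °C → rt
Reagents that add atoms: acetic anhydride, CC(=O)OC(C)=O
Why: DMAP-catalysed acetylation installs the C9 acetate of the target with retention, since only the O–H bond reacts.

Step 14
Reactants: 21 (1R,2Z,5Z,7Z,9R)-9-{(2R)-1-[(tert-butyldimethylsilyl)oxy]propan-2-yl}-2,6-dimethylcyclodeca-2,5,7-trien-1-yl acetate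
Product: 22 (1R,2Z,5Z,7Z,9R)-9-[(2R)-1-hydroxypropan-2-yl]-2,6-dimethylcyclodeca-2,5,7-trien-1-yl acetate
Conditions: HF·pyridine, pyridine, THF, 0 °C
Reagents that add atoms: none
Why: Buffered fluoride desilylation frees the primary alcohol without the basic conditions that could cleave or shift the allylic acetate.

Step 15
Reactants: 22 (1R,2Z,5Z,7Z,9R)-9-[(2R)-1-hydroxypropan-2-yl]-2,6-dimethylcyclodeca-2,5,7-trien-1-yl acetate
Product: 24 (2R)-2-[(1R,2Z,4Z,7Z,9R)-9-acetoxy-4,8-dimethylcyclodeca-2,4,7-trien-1-yl]propanoic acid, via aldehyde 23 (not isolated)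
Conditions: TEMPO (20 mol %), PhI(OAc)2 (2.5 equiv), MeCN/pH 7 buffer 1:1, rt
Reagents that add atoms: water, O
Why: TEMPO/PhI(OAc)2 oxidation in aqueous medium carries the saturated primary alcohol through the aldehyde hydrate to the acid near neutral pH, which should keep C11 from epimerising.

Step 16
Reactants: 24 (2R)-2-[(1R,2Z,4Z,7Z,9R)-9-acetoxy-4,8-dimethylcyclodeca-2,4,7-trien-1-yl]propanoic acid
Product: 25 (3S,6S,7S,9R,11R)-3,9-diacetoxygermacra-1(10)Z,4Z-dien-12,6-olide (target)
Conditions: Pd(OAc)2 (10 mol %), p-benzoquinone (2 equiv), acetone/AcOH 4:1, chloride-free, rt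
Reagents that add atoms: acetic acid, CC(=O)O
Why: Palladium(II)/benzoquinone 1,4-acetoxylactonisation of a conjugated diene; the tethered carboxylate adds to C6 anti to Pd from the face that carries C11 in the A(1,3)-minimised rotamer (H7 in the plane of the Z C5=C6 bond), which gives the trans-fused γ-lactone (6S), and in chloride-free medium acetate passes from Pd to C3 of the π-allyl unit on the opposite face (3S, trans-1,4), leaving C4=C5 Z because the diene reacts in its cisoid form.

## Compound list

1 | propane-1,3-diylbis(triphenylphosphonium) dibromide | [Br-].[Br-].c1ccccc1[P+](c1ccccc1)(c1ccccc1)CCC[P+](c1ccccc1)(c1ccccc1)c1ccccc1 | starting material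
2 | 1-[(tert-butyldimethylsilyl)oxy]propan-2-one | CC(=O)CO[Si](C)(C)C(C)(C)C | starting material
3 | propane-1,3-diylidenebis(triphenylphosphorane) (bis-ylide) | c1ccccc1P(c1ccccc1)(c1ccccc1)=CCC=P(c1ccccc1)(c1ccccc1)c1ccccc1 | intermediate
4 | (2Z,5Z)-1,7-bis[(tert-butyldimethylsilyl)oxy]-2,6-dimethylhepta-2,5-diene | CC(C)(C)[Si](C)(C)OC/C(C)=C\C/C=C(/C)CO[Si](C)(C)C(C)(C)C | intermediate
5 | (2Z,5Z)-2,6-dimethylhepta-2,5-diene-1,7-diol | OC/C(C)=C\C/C=C(/C)CO | intermediate
6 | (2Z,5Z)-7-hydroxy-2,6-dimethylhepta-2,5-dienal | O=C/C(C)=C\C/C=C(/C)CO | intermediate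
7 | methyl (S)-3-hydroxy-2-methylpropanoate | COC(=O)[C@@H](C)CO | starting material
8 | methyl (S)-3-[(tert-butyldimethylsilyl)oxy]-2-methylpropanoate | COC(=O)[C@@H](C)CO[Si](C)(C)C(C)(C)C | intermediate
9 | (S)-3-[(tert-butyldimethylsilyl)oxy]-2-methylpropanal | O=C[C@@H](C)CO[Si](C)(C)C(C)(C)C | intermediate
10 | (R)-tert-butyldimethyl[(2-methylbut-3-yn-1-yl)oxy]silane | C#C[C@@H](C)CO[Si](C)(C)C(C)(C)C | intermediate
11 | chlorobis(cyclopentadienyl){(1E,3R)-4-[(tert-butyldimethylsilyl)oxy]-3-methylbut-1-en-1-yl}zirconium | Cl[Zr](C1C=CC=C1)(C1C=CC=C1)/C=C/[C@@H](C)CO[Si](C)(C)C(C)(C)C | intermediate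
12 | methyl{(1E,3R)-4-[(tert-butyldimethylsilyl)oxy]-3-methylbut-1-en-1-yl}zinc | C[Zn]/C=C/[C@@H](C)CO[Si](C)(C)C(C)(C)C | intermediate
13 | (2Z,5Z,7R,8E,10R)-11-[(tert-butyldimethylsilyl)oxy]-2,6,10-trimethylundeca-2,5,8-triene-1,7-diol | OC/C(C)=C\C/C=C(/C)[C@H](O)/C=C/[C@@H](C)CO[Si](C)(C)C(C)(C)C | intermediate
14 | (2Z,5Z,7R,8E,10R)-11-[(tert-butyldimethylsilyl)oxy]-7-hydroxy-2,6,10-trimethylundeca-2,5,8-trienal | O=C/C(C)=C\C/C=C(/C)[C@H](O)/C=C/[C@@H](C)CO[Si](C)(C)C(C)(C)C | intermediate
15 | (2Z,5Z,7R,8E,10R)-11-[(tert-butyldimethylsilyl)oxy]-7-hydroxy-2,6,10-trimethylundeca-2,5,8-trienoic acid | OC(=O)/C(C)=C\C/C=C(/C)[C@H](O)/C=C/[C@@H](C)CO[Si](C)(C)C(C)(C)C | intermediate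
16 | mixed anhydride of 15 with 2-methyl-6-nitrobenzoic acid | Cc1cccc([N+](=O)[O-])c1C(=O)OC(=O)/C(C)=C\C/C=C(/C)[C@H](O)/C=C/[C@@H](C)CO[Si](C)(C)C(C)(C)C | intermediate
17 | (3Z,6Z,8R)-8-{(1E,3R)-4-[(tert-butyldimethylsilyl)oxy]-3-methylbut-1-en-1-yl}-3,7-dimethyl-5,8-dihydro-2H-oxocin-2-one | O=C1O[C@H](/C=C/[C@@H](C)CO[Si](C)(C)C(C)(C)C)/C(C)=C\C/C=C1/C | intermediate
18 | (3Z,6Z,8R)-8-{(1E,3R)-4-[(tert-butyldimethylsilyl)oxy]-3-methylbut-1-en-1-yl}-3,7-dimethyl-2-methylidene-5,8-dihydro-2H-oxocine | C=C1O[C@H](/C=C/[C@@H](C)CO[Si](C)(C)C(C)(C)C)/C(C)=C\C/C=C1/C | intermediate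
19 | (2Z,5Z,7Z,9R)-9-{(2R)-1-[(tert-butyldimethylsilyl)oxy]propan-2-yl}-2,6-dimethylcyclodeca-2,5,7-trien-1-one | O=C1C[C@@H]([C@@H](C)CO[Si](C)(C)C(C)(C)C)/C=C\C(C)=C/C/C=C1/C | intermediate
20 | (1R,2Z,5Z,7Z,9R)-9-{(2R)-1-[(tert-butyldimethylsilyl)oxy]propan-2-yl}-2,6-dimethylcyclodeca-2,5,7-trien-1-ol | O[C@@H]1C[C@@H]([C@@H](C)CO[Si](C)(C)C(C)(C)C)/C=C\C(C)=C/C/C=C1/C | intermediate
21 | (1R,2Z,5Z,7Z,9R)-9-{(2R)-1-[(tert-butyldimethylsilyl)oxy]propan-2-yl}-2,6-dimethylcyclodeca-2,5,7-trien-1-yl acetate | CC(=O)O[C@@H]1C[C@@H]([C@@H](C)CO[Si](C)(C)C(C)(C)C)/C=C\C(C)=C/C/C=C1/C | intermediate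
22 | (1R,2Z,5Z,7Z,9R)-9-[(2R)-1-hydroxypropan-2-yl]-2,6-dimethylcyclodeca-2,5,7-trien-1-yl acetate | CC(=O)O[C@@H]1C[C@@H]([C@@H](C)CO)/C=C\C(C)=C/C/C=C1/C | intermediate
23 | (1R,2Z,5Z,7Z,9R)-2,6-dimethyl-9-[(2R)-1-oxopropan-2-yl]cyclodeca-2,5,7-trien-1-yl acetate | CC(=O)O[C@@H]1C[C@@H]([C@@H](C)C=O)/C=C\C(C)=C/C/C=C1/C | intermediate
24 | (2R)-2-[(1R,2Z,4Z,7Z,9R)-9-acetoxy-4,8-dimethylcyclodeca-2,4,7-trien-1-yl]propanoic acid | CC(=O)O[C@@H]1C[C@@H]([C@@H](C)C(=O)O)/C=C\C(C)=C/C/C=C1/C | intermediate
25 | (3S,6S,7S,9R,11R)-3,9-diacetoxygermacra-1(10)Z,4Z-dien-12,6-olide | CC(=O)O[C@H]1C/C=C(/C)[C@H](OC(C)=O)C[C@@H]2[C@@H](/C=C\1C)OC(=O)[C@@H]2C | target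

## Step count and risks

Total step count: 16. Longest linear sequence: 13 (steps 1–3 and 7–16).

**Step 11.** Four things may go wrong:
- slow methylenation of the hindered, conjugated lactone;
- hydrolysis of the dienol ether before it rearranges;
- leakage of the [3,3] shift into the endocyclic allyl arm;
- a [1,5]-hydrogen shift of the new Z,Z-diene at the temperature needed.

The fallback sets out from 17 and comes back at 19. It replaces the thermal one-pot pericyclic event with a two-stage, metal-templated sequence. Lactone 17 is methylenated with the Tebbe reagent at −40 °C in THF/pyridine, and dienol ether 18 is isolated on basic alumina. It is then rearranged at room temperature with PdCl2(MeCN)2. In this stepwise cyclisation-induced rearrangement Pd(II) binds only the unhindered 1,2-disubstituted C6=C7 alkene. An allyl arm with a substituent on its central carbon (C4–CH3) is inert in this mode, so arm selection rests on the catalyst and the hydrogen shift is avoided. No new compound is made.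

**Step 16.** What may go wrong is loss of facial or 1,4-regiocontrol in the palladation of the flexible ten-membered diene. Syn–anti equilibration at the π-allyl stage could also erode the C4=C5 geometry or the trans relation of O3 and O6.

The fallback sets out from 24 and comes back at 25, and it builds the two C–O bonds by cycloaddition instead.
- Singlet oxygen (tetraphenylporphyrin, O2, hν, CH2Cl2, −78 °C) should add [4+2] to the cisoid diene on the face away from C11, giving the 3,6-endoperoxide acid F1.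
- Thiourea in MeOH reduces the O–O bond to the cis-3,6-diol acid F2.
- The C6 hydroxyl of F2 closes onto the acid (cat. PPTS) to give the trans-fused 3-epi-hydroxy lactone F3.
- A Mitsunobu reaction (PPh3, DIAD, AcOH) then inverts C3 and installs the acetate of 25.

**Step 10.** Three things may go wrong:
- Z-to-E isomerisation of the activated 2-methylenoyl unit by reversible DMAP addition;
- conjugate addition of the C5 hydroxyl to C1;
- intermolecular esterification competing with eight-membered ring closure.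

The fallback sets out from 14 and comes back at 17, skipping acid 15 and the mixed anhydride. It is an N-heterocyclic-carbene-catalysed oxidative esterification (triazolium precatalyst, DBU, 3,3′,5,5′-tetra-tert-butyldiphenoquinone, toluene, high dilution). This converts the enal directly into an acyl azolium that the C5 hydroxyl captures. No new compound is made.

## Further compounds

F1 | step 16 | 3,6-endoperoxide acid (3α,6α-epidioxy, C4=C5 in the dioxine ring) | CC(=O)O[C@@H]1C[C@@H]([C@@H](C)C(=O)O)[C@@H]2OO[C@H](C/C=C1/C)C(C)=C2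
F2 | step 16 | cis-3,6-diol acid | CC(=O)O[C@@H]1C[C@@H]([C@@H](C)C(=O)O)[C@H](O)/C=C(/C)[C@H](O)C/C=C1/C
F3 | step 16 | 3-epi-hydroxy lactone (9-acetate, free 3-OH) | O[C@@H]1C/C=C(/C)[C@H](OC(C)=O)C[C@@H]2[C@@H](/C=C\1C)OC(=O)[C@@H]2C
F0 | step 11 | none | none
F0 | step 10 | none | none
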